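**Strategy.** Ring atoms: C1 (quaternary, CH3/chlorovinyl), C2 (CH2), C3 (CBr), C4 (CHCl), C5 (CH2), C6 (CHCl). Everything rests on cutting C2–C3 and C6–C1 of the cyclohexane. The key step exploits the 1,3-placed heteroatoms on C4 and C6 and the quaternary C1 next to C6: they are the imprint of a 1-chloro-3-silyloxybutadiene and methacrolein. One catalytic enantioselective endo Diels–Alder reaction closes the ring and sets C1 and the neopentyl C6–Cl centre, cis to the formyl group. The precursors are two achiral four-carbon pieces. The C4 ketone so unveiled later brings in C4–Cl and the CH2Cl carbon; Br comes last.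

Key step: step 2

Assumption: the sense of induction in step 2 is taken from the formyl C–H···O binding model of 2-substituted acroleins on N-protonated oxazaborolidines; if the adduct proved antipodal, the equally available (S)-catalyst would be used with nothing else changed.

Step 1
Reactants: 1 (E)-4-chlorobut-3-en-2-one
Product: 3 [(3E)-4-chlorobuta-1,3-dien-2-yl]oxy-tri(propan-2-yl)silane, via sodium dienolate 2 (not isolated)
Conditions: NaN(SiMe3)2, THF, −78 °C; then iPr3SiOSO2CF3, −78 → 0 °C
Reagents that add atoms: triisopropylsilyl trifluoromethanesulfonate, CC(C)[Si](OS(=O)(=O)C(F)(F)F)(C(C)C)C(C)C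
Why: Silyl enol ether formation: the hindered amide should remove a methyl proton kinetically rather than add to the β-chloroenone, and O-silylation of the cross-conjugated enolate gives the 2-silyloxy diene with the E chloroalkene untouched; no stereocentre is formed.

Step 2
Reactants: 3 [(3E)-4-chlorobuta-1,3-dien-2-yl]oxy-tri(propan-2-yl)silane; 4 methacrolein (2-methylprop-2-enal)
Product: 6 (1S,2S)-2-chloro-1-methyl-4-oxocyclohexane-1-carbaldehyde, via silyl enol ether cycloadduct 5 (not isolated)
Conditions: (R)-tetrahydro-1-(2-methylphenyl)-3,3-diphenyl-1H,3H-pyrrolo[1,2-c][1,3,2]oxazaborole (20 mol %), HN(SO2CF3)2 (18 mol %), CH2Cl2, −78 → −40 °C; then 1 M aq HCl, THF, −20 → 0 °C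
Reagents that add atoms: none
Why: The N-protonated oxazaborolidine binds methacrolein through B···O and a formyl C–H···O contact, and the diene adds in a concerted but asynchronous [4+2] cycloaddition in which the nucleophilic CH2 terminus of the silyl enol ether (C3) bonds ahead to the β-carbon (C2) while C6 closes on the α-carbon (C1). The closest known reaction type is the oxazaborolidinium-catalysed Diels–Alder reaction of 2-silyloxybutadienes with 2-substituted acroleins. The only ring formed, the six-membered carbocycle, is closed by intermolecular suprafacial–suprafacial [4π+2π] addition. C1 is controlled by the catalyst, whose phenyl group covers the Re face of the s-trans enal so that C6 arrives on the Si face (1S); C6 is controlled relative to C1 by the E geometry of the chloroalkene together with the endo position of the coordinated formyl group, which puts Cl cis to CHO (2S in 6). The step needs regioselectivity, secured because the C4 silyloxy group (para rule) and the C6 chlorine (ortho rule) both polarise the diene towards C3, chemoselectivity for C=C over C=O, known for this catalyst class, and endo selectivity, usual for acyclic dienes with Lewis-acid-bound 2-substituted acroleins. Adduct 5 is an allylic chloride activated by the enol ether, so the bulky silyl group, the low temperature and the cold acidic quench, which protonates C5 before chloride can leave, are what should keep C6–Cl in place.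

Step 3
Reactants: 6 (1S,2S)-2-chloro-1-methyl-4-oxocyclohexane-1-carbaldehyde
Product: 7 (3S,4S)-3-chloro-4-[(E)-2-chloroethenyl]-4-methylcyclohexan-1-one
Conditions: CrCl2 (6 equiv), CHCl3 (2.5 equiv), THF, 65 °C
Reagents that add atoms: chloroform, ClC(Cl)Cl
Why: Takai olefination: the geminal dichromium species from CHCl3 adds to the aldehyde much faster than to the ketone and its elimination gives the E chloroalkene, while the secondary alkyl chloride is inert to divalent chromium and the medium is not basic, so no stereocentre is touched.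

Step 4
Reactants: 7 (3S,4S)-3-chloro-4-[(E)-2-chloroethenyl]-4-methylcyclohexan-1-one
Product: 9 (4S,5S)-2,4-dichloro-5-[(E)-2-chloroethenyl]-5-methylcyclohex-1-ene-1-carbaldehyde, via chlorovinyl iminium chloride 8 (not isolated)
Conditions: POCl3 (3 equiv), DMF (4 equiv), ClCH2CH2Cl, 0 → 45 °C; then ice–water
Reagents that add atoms: N,N-dimethylformamide, CN(C)C=O; phosphoryl chloride, O=P(Cl)(Cl)Cl; water, O
Why: Vilsmeier–Haack–Arnold haloformylation: in this acidic medium the ketone should enolise and react at C3, the α-carbon remote from the bulky and inductively deactivating C6–Cl/C1 array (the side on which 3-substituted cyclohexanones react), so C3 receives the formyl carbon and C4 its chlorine in one step without a base that would expel the β-chloride.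

Step 5
Reactants: 9 (4S,5S)-2,4-dichloro-5-[(E)-2-chloroethenyl]-5-methylcyclohex-1-ene-1-carbaldehyde
Product: 10 [(4S,5S)-2,4-dichloro-5-[(E)-2-chloroethenyl]-5-methylcyclohex-1-en-1-yl]methanol
Conditions: NaBH4, MeOH, 0 °C
Reagents that add atoms: none
Why: Borohydride 1,2-reduction of a β-chloro enal, the usual behaviour of 2-chlorocyclohexenecarbaldehydes, leaves the vinyl and alkyl chlorides alone and creates no stereocentre.

Step 6
Reactants: 10 [(4S,5S)-2,4-dichloro-5-[(E)-2-chloroethenyl]-5-methylcyclohex-1-en-1-yl]methanol
Product: 13 (1S,2S,4R)-2,4-dichloro-1-[(E)-2-chloroethenyl]-1-methyl-5-methylidenecyclohexane, via N-allylic sulfonylhydrazine 11 (not isolated), via allylic diazene 12 (not isolated)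
Conditions: 2-nitrobenzenesulfonohydrazide, PPh3, diethyl azodicarboxylate, THF, −30 °C, then 23 °C
Reagents that add atoms: none
Why: Myers reductive allylic transposition: Mitsunobu alkylation of the sulfonylhydrazide, loss of sulfinic acid and retro-ene loss of N2 move the alkene to the exocyclic position and hand H to C4; the diazene arm should reach C4 over the ring face opposite the axial chlorovinyl group, so H enters axially on the face of the C1 methyl and Cl ends equatorial, cis to C6–Cl (4R).

Step 7
Reactants: 13 (1S,2S,4R)-2,4-dichloro-1-[(E)-2-chloroethenyl]-1-methyl-5-methylidenecyclohexane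
Product: 14 (1R,2R,4S,5S)-2,4-dichloro-1-(chloromethyl)-5-[(E)-2-chloroethenyl]-5-methylcyclohexan-1-ol
Conditions: trichloroisocyanuric acid (0.37 equiv), acetone–H2O 4:1, 0 °C
Reagents that add atoms: trichloroisocyanuric acid, O=C1N(Cl)C(=O)N(Cl)C(=O)N1Cl; water, O
Why: Markovnikov chlorohydrin formation (electrophilic cohalogenation): the 1,1-disubstituted alkene is far more nucleophilic than the chlorovinyl group, the chloronium ion should form on the open equatorial face and water should open it at the tertiary C3 by axial attack, as with methylenecyclohexanes and methallyl chloride, which gives axial OH and equatorial CH2Cl (1R in 14).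

Step 8
Reactants: 14 (1R,2R,4S,5S)-2,4-dichloro-1-(chloromethyl)-5-[(E)-2-chloroethenyl]-5-methylcyclohexan-1-ol
Product: 16 (1R,2R,4S,5S)-1-bromo-2,4-dichloro-1-(chloromethyl)-5-[(E)-2-chloroethenyl]-5-methylcyclohexane, via alkoxydibromoborane 15 (not isolated)
Conditions: BBr3 (1.2 equiv), CH2Cl2, −78 → −10 °C; then water
Reagents that add atoms: boron tribromide, BrB(Br)Br
Why: Substitution of a tertiary alcohol by bromide through its dibromoborate (SN1 with neighbouring-group participation): the C3–O bond should ionise with help from the antiperiplanar chlorine of CH2Cl, and bromide released from the departing borate on the same face opens the spiro chloronium ion at the tertiary carbon, so Br takes the axial site of OH with retention, which is also the more stable C3 epimer (Br axial, CH2Cl equatorial) on which either C3 epimer of 14 should converge, while the equatorial C4–Cl lies near the nodal plane and cannot bridge.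

**Compound list**
1 | (E)-4-chlorobut-3-en-2-one | CC(=O)/C=C/Cl | starting material
2 | sodium (3E)-4-chlorobuta-1,3-dien-2-olate | [Na+].C=C([O-])/C=C/Cl | intermediate
3 | [(3E)-4-chlorobuta-1,3-dien-2-yl]oxy-tri(propan-2-yl)silane | C=C(O[Si](C(C)C)(C(C)C)C(C)C)/C=C/Cl | intermediate
4 | methacrolein (2-methylprop-2-enal) | C=C(C)C=O | starting material
5 | (1S,2S)-2-chloro-1-methyl-4-[tri(propan-2-yl)silyloxy]cyclohex-3-ene-1-carbaldehyde | C[C@@]1(C=O)CCC(O[Si](C(C)C)(C(C)C)C(C)C)=C[C@@H]1Cl | intermediate
6 | (1S,2S)-2-chloro-1-methyl-4-oxocyclohexane-1-carbaldehyde | C[C@@]1(C=O)CCC(=O)C[C@@H]1Cl | intermediate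
7 | (3S,4S)-3-chloro-4-[(E)-2-chloroethenyl]-4-methylcyclohexan-1-one | C[C@@]1(/C=C/Cl)CCC(=O)C[C@@H]1Cl | intermediate
8 | [(4S,5S)-2,4-dichloro-5-[(E)-2-chloroethenyl]-5-methylcyclohex-1-en-1-yl]methylidene-dimethylammonium chloride | C[C@@]1(/C=C/Cl)CC(C=[N+](C)C)=C(Cl)C[C@@H]1Cl.[Cl-] | intermediate
9 | (4S,5S)-2,4-dichloro-5-[(E)-2-chloroethenyl]-5-methylcyclohex-1-ene-1-carbaldehyde | C[C@@]1(/C=C/Cl)CC(C=O)=C(Cl)C[C@@H]1Cl | intermediate
10 | [(4S,5S)-2,4-dichloro-5-[(E)-2-chloroethenyl]-5-methylcyclohex-1-en-1-yl]methanol | C[C@@]1(/C=C/Cl)CC(CO)=C(Cl)C[C@@H]1Cl | intermediate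
11 | N-{[(4S,5S)-2,4-dichloro-5-[(E)-2-chloroethenyl]-5-methylcyclohex-1-en-1-yl]methyl}-2-nitrobenzenesulfonohydrazide | C[C@@]1(/C=C/Cl)CC(CN(N)S(=O)(=O)c2ccccc2[N+](=O)[O-])=C(Cl)C[C@@H]1Cl | intermediate
12 | {[(4S,5S)-2,4-dichloro-5-[(E)-2-chloroethenyl]-5-methylcyclohex-1-en-1-yl]methyl}diazene | C[C@@]1(/C=C/Cl)CC(CN=N)=C(Cl)C[C@@H]1Cl | intermediate
13 | (1S,2S,4R)-2,4-dichloro-1-[(E)-2-chloroethenyl]-1-methyl-5-methylidenecyclohexane | C[C@@]1(/C=C/Cl)CC(=C)[C@H](Cl)C[C@@H]1Cl | intermediate
14 | (1R,2R,4S,5S)-2,4-dichloro-1-(chloromethyl)-5-[(E)-2-chloroethenyl]-5-methylcyclohexan-1-ol | C[C@@]1(/C=C/Cl)C[C@@](O)(CCl)[C@H](Cl)C[C@@H]1Cl | intermediate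
15 | dibromoborate ester of 14 (C3–O–BBr2) | C[C@@]1(/C=C/Cl)C[C@@](OB(Br)Br)(CCl)[C@H](Cl)C[C@@H]1Cl | intermediate
16 | (1R,2R,4S,5S)-1-bromo-2,4-dichloro-1-(chloromethyl)-5-[(E)-2-chloroethenyl]-5-methylcyclohexane | C[C@@]1(/C=C/Cl)C[C@@](Br)(CCl)[C@H](Cl)C[C@@H]1Cl | target

Total step count: 8. Longest linear sequence: 8 steps (1 → 16).

**Steps most likely to fail**

Step 8. Ionisation at C3 is slowed by two β-chlorines. Forcing it may open side channels:
- a 1,2-hydride shift from C4;
- loss of a proton to give an alkene;
- attack of bromide at the CH2 end of the chloronium ion, which scrambles the halogens;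
- capture of bromide from the wrong face.

The fallback avoids any cation. It sets out from 10 and comes back at 16. PPh3 and hexachloroacetone turn the alcohol into the allylic chloride (4S,5S)-1,5-dichloro-2-(chloromethyl)-4-[(E)-2-chloroethenyl]-4-methylcyclohex-1-ene F1. HBr is then added to the tetrasubstituted chloroalkene by a radical chain (HBr, dibenzoyl peroxide or light, pentane, −78 to 0 °C). The bromine atom adds to C3, and the α-chloro radical at C4 takes H from HBr anti to the bridging bromine. This anti addition is the known way from 1-chlorocyclohexenes to cis-1-bromo-2-chlorocyclohexanes. Diaxial addition should lead to the chair with both ring chlorines equatorial. Low temperature and excess HBr are meant to spare the chlorovinyl group.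

Step 2. Three things may go wrong:
- the allylic chloride of 5 ionises with help from the enol ether, which leads to loss of silyl chloride (enone formation) or epimerisation at C6;
- the chlorodiene reacts sluggishly at the hindered C6–C1 bond;
- a stepwise Michael pathway erodes the endo selectivity.

The fallback changes the diene. It sets out from 1 and comes back at 6. Isopropenyl acetate and catalytic TsOH give the enol ester (3E)-4-chlorobuta-1,3-dien-2-yl acetate F2. F2 is combined with 4 under the same oxazaborolidine, now activated with AlBr3, at −40 to −20 °C. This gives (3S,4S)-3-chloro-4-formyl-4-methylcyclohex-1-en-1-yl acetate F3. The weaker donor in F3 no longer labilises the chloride. HCl in MeOH at 0 °C then transesterifies F3 to 6.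

Step 4. Formylation may take place at C5, or HCl may be lost from the β-chloro ketone in warm POCl3/DMF. The fallback puts chlorine on C4 by substitution instead. It sets out from 7 and comes back at 13.
- Dimethylmethyleneammonium iodide in MeCN (Mannich reaction through the enol) gives (4S,5S)-5-chloro-4-[(E)-2-chloroethenyl]-2-[(dimethylamino)methyl]-4-methylcyclohexan-1-one F4 as a mixture at C2.
- MeI gives the trimethylammonium iodide F5.
- Aqueous NaHCO3 releases the enone (4S,5S)-5-chloro-4-[(E)-2-chloroethenyl]-4-methyl-2-methylidenecyclohexan-1-one F6.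
- Corey–Bakshi–Shibata reduction with (R)-tetrahydro-1-methyl-3,3-diphenyl-1H,3H-pyrrolo[1,2-c][1,3,2]oxazaborole and catecholborane should give the axial alcohol (1S,4S,5S)-5-chloro-4-[(E)-2-chloroethenyl]-4-methyl-2-methylidenecyclohexan-1-ol F7.
- PPh3 and hexachloroacetone (Appel-type SN2 with inversion and little allylic shift) lead to 13.

**Further compounds**
F1 | step 8 | (4S,5S)-1,5-dichloro-2-(chloromethyl)-4-[(E)-2-chloroethenyl]-4-methylcyclohex-1-ene | C[C@@]1(/C=C/Cl)CC(CCl)=C(Cl)C[C@@H]1Cl
F2 | step 2 | (3E)-4-chlorobuta-1,3-dien-2-yl acetate | C=C(OC(C)=O)/C=C/Cl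
F3 | step 2 | (3S,4S)-3-chloro-4-formyl-4-methylcyclohex-1-en-1-yl acetate | C[C@@]1(C=O)CCC(OC(C)=O)=C[C@@H]1Cl
F4 | step 4 | (4S,5S)-5-chloro-4-[(E)-2-chloroethenyl]-2-[(dimethylamino)methyl]-4-methylcyclohexan-1-one | C[C@@]1(/C=C/Cl)CC(CN(C)C)C(=O)C[C@@H]1Cl
F5 | step 4 | {[(4S,5S)-4-chloro-5-[(E)-2-chloroethenyl]-5-methyl-2-oxocyclohexyl]methyl}trimethylammonium iodide | C[C@@]1(/C=C/Cl)CC(C[N+](C)(C)C)C(=O)C[C@@H]1Cl.[I-]
F6 | step 4 | (4S,5S)-5-chloro-4-[(E)-2-chloroethenyl]-4-methyl-2-methylidenecyclohexan-1-one | C[C@@]1(/C=C/Cl)CC(=C)C(=O)C[C@@H]1Cl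
F7 | step 4 | (1S,4S,5S)-5-chloro-4-[(E)-2-chloroethenyl]-4-methyl-2-methylidenecyclohexan-1-ol | C[C@@]1(/C=C/Cl)CC(=C)[C@@H](O)C[C@@H]1Cl
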